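The Q left over in a flask is its clock. Call θ = ln(Q charged / Q left) the exposure; it equals k, the constant of Q + G -> D, times G summed over time. Each later addition also takes one G, so at one temperature D, X and the sum of E and Z follow θ, with that sum starting as its cube, while the split between E and Z, which takes no G, runs on clock time. Z was not read in the earlier runs, so I reckon E as if it held the sum.

| flask | Q | G | temperature | remark | time |
|---|---|---|---|---|---|
| Monday's | 0.019 M | 0.11 M | 55 °C | run made earlier |  |
| Sunday's | 0.080 M | 0.11 M | 66 °C | run made earlier |  |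
| midnight | 0.10 M | 0.110 M | 60 °C |  | 10 min |
| noon | 0.030 M | 0.110 M | 60 °C |  | 3.0 min |

- Monday's (time / min: E / %, Q / %): 1.33: 2, 63; 4.00: 21, 30; 6.00: 36, 21; 10.0: 57, 9
- Sunday's (time / min: E / %, Q / %): 0.833: 0, 62; 2.00: 9, 43; 4.00: 14, 35; 10.0: 14, 29

(readings scatter by 2 percentage points)

- what may be going on: G + X -> E; G + D -> X; Q + G -> D; E <-> Z

- the flask that ends with the higher amount of E, in percent of the Q charged, or "neither" when 2 percentage points or less lies between them (midnight / noon / neither)
- final E, as a percentage of the Q charged, in midnight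
- final E, as a percentage of the Q charged, in noon

Which numbers must you know well? For midnight the time hardly counts, and k with it: in Sunday's run, with 1.38 G per Q, E reads 14 % at 4.00 min and 14 % at 10.0 min. What counts there is G per Q, 1.10, less than the 3 one E takes, which makes G the limiting reagent. Sunday stalled at θ = 1.24, so scaling by G per Q gives midnight 0.990.

Noon, with 3.67 G per Q, is still running at its end, so k and time count. Monday's Q, with G in excess, gives k = 2.74 M⁻¹ min⁻¹ at 55 °C. Sunday's first reading gives 5.22 M⁻¹ min⁻¹ at 66 °C, so I take 3.78 M⁻¹ min⁻¹ at 60 °C. Noon's exposure, k times G charged times time, is then 1.25.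

Near that θ, Monday read E 21 % and Sunday 14 %, so I reckon noon at 17.5 %. Midnight I reckon from Sunday's last reading, taken at 10.0 min as midnight ends at 10 min: passing over that Sunday ran at 66 °C, the cube of the ratio of their θ puts midnight at 7.17 %. A scatter of 2 percentage points in Monday's Q shifts noon's θ by 2.77 %, since the k at 60 °C takes half of Monday's error, and through the cube that is 1.5 points on noon's E, less than the gap between my two flasks.

The forecast gave 9.5 % for midnight and 14 % for noon, my noon standing higher and my midnight lower, and it chose noon: “Noon is probably higher, but only modestly”.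

The flask gives 10.2 % in midnight and 17.9 % in noon, so noon ends higher.

    G + X → E (k = 4.90 M⁻¹ min⁻¹, Ea = 43.0 kJ mol⁻¹)
    G + D → X (k = 9.80 M⁻¹ min⁻¹, Ea = 46.0 kJ mol⁻¹)
    Q + G → D (k = 4.30 M⁻¹ min⁻¹, Ea = 60.0 kJ mol⁻¹)
    E ⇌ Z (K = 0.220, k = 0.130 min⁻¹, Ea = 92.0 kJ mol⁻¹, ΔH = 7.00 kJ mol⁻¹)
    (constants at 60 °C)

Midnight keeps 0.54 % of its G at 10.0 min, and its E is 10.2 % at 100 min. Noon's 32.1 % of Q reads θ = 1.14, less than the reckoned 1.25, while its G fell to 63 % of the charge.

For noon's neighbour with 0.19 M of G, θ scales to 2.15. That lies above Monday's 1.56 and below its 2.41, where E read 36 % and 57 %. The computed neighbour holds 43.7 % of E, with 13.8 % of Q left.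

(The readings were computed from invented constants.)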